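**Plan**

Chroman numbering is used: O1, C2, C3, C4, C4a to C8a; ring A is the benzoate ring, ring B the pyran ring.

1. Retrosynthesis: the side-chain alkene is cut by cross-metathesis (C2-allyl plus 2-methylbut-3-en-2-ol); C3–OAc is traced through C3–OH to a C3–B bond; ring B is then cut at C4–C3 and O1–C2 in one stroke.
2. Enabling feature: O1 and the benzylic C4 are ortho on ring A, a latent 1-oxadiene O1=C8a–C4a=C4 (ortho-quinone methide). C2 is fully substituted and the C3 oxygen can be carried as boron, which polarises a C3=C2 alkene the right way.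
3. Forward: (Z)-alkenyl MIDA boronate from propyne (steps 1–2); quinone methide precursor from methyl 3-formyl-4-hydroxybenzoate (steps 3–4); the [4+2] cycloaddition builds ring B on ring A (step 5); then C–B oxidation, acetylation and chain completion (steps 6–8).
4. Stereochemistry: the cis C2/C3 relationship comes from the Z alkene through the suprafacial cycloaddition and the stereoretentive C–B oxidation. The absolute configuration comes from a lipase-catalysed enantiomer-selective acetylation, which also installs the acetate. The E side-chain alkene comes from cross-metathesis.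

Key step: step 5

Remark: compounds 10, 11 and 12 are racemic (cis); each is written with the SMILES of its (2R,3R)-enantiomer, the one that step 7 carries on.

**Route**

Step 1
Reactants: 1 propyne; 2 diethyl prop-2-en-1-yl phosphate (diethyl allyl phosphate)
Product: 3 (Z)-4,4,5,5-tetramethyl-2-(2-methylpenta-1,4-dien-1-yl)-1,3,2-dioxaborolane (boron cis to the allyl CH2)
Conditions: B2pin2, CuCl (5 mol %), PCy3 (6 mol %), KOtBu, THF, 0 °C to rt
Reagents that add atoms: bis(pinacolato)diboron, CC1(C)OB(OC1(C)C)B1OC(C)(C)C(C)(C)O1
Why: Copper-catalysed borylallylation (carboboration) of a terminal alkyne: syn addition of Cu–Bpin should place boron on the terminal carbon and copper on the methyl-bearing carbon, and allylation of that alkenylcopper with retention fixes boron cis to the allyl group, the Z geometry the route needs.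

Step 2
Reactants: 3 (Z)-4,4,5,5-tetramethyl-2-(2-methylpenta-1,4-dien-1-yl)-1,3,2-dioxaborolane
Product: 5 6-methyl-2-[(1Z)-2-methylpenta-1,4-dien-1-yl]-1,3,6,2-dioxazaborocane-4,8-dione (the MIDA boronate), via boronic acid 4 (not isolated)
Conditions: NaIO4, NH4OAc, acetone/H2O, rt; then MIDA anhydride, dioxane, 70 °C
Reagents that add atoms: N-methyliminodiacetic anhydride (MIDA anhydride), CN1CC(=O)OC(=O)C1
Why: Periodate cleavage of the pinacol ester followed by condensation of the boronic acid with MIDA anhydride is the standard two-stage ligand exchange to a tetracoordinate MIDA boronate, and it leaves the alkene geometry untouched.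

Step 3
Reactants: 6 methyl 3-formyl-4-hydroxybenzoate
Product: 7 methyl 3-[(dimethylamino)methyl]-4-hydroxybenzoate
Conditions: Me2NH (2 M in THF), NaBH(OAc)3, AcOH, ClCH2CH2Cl, rt
Reagents that add atoms: dimethylamine, CNC
Why: Reductive amination of a salicylaldehyde through its iminium ion, with a hydride donor that leaves the methyl ester alone.

Step 4
Reactants: 7 methyl 3-[(dimethylamino)methyl]-4-hydroxybenzoate
Product: 8 [2-hydroxy-5-(methoxycarbonyl)phenyl]-N,N,N-trimethylmethanaminium iodide
Conditions: MeI, acetone, rt (salt filtered off)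
Reagents that add atoms: iodomethane, CI
Why: Menshutkin N-alkylation, in which the tertiary amine is far more nucleophilic than the un-ionised, ester-deactivated phenol, installs the benzylic trimethylammonium leaving group needed for quinone methide formation.

Step 5
Reactants: 8 [2-hydroxy-5-(methoxycarbonyl)phenyl]-N,N,N-trimethylmethanaminium iodide; 5 6-methyl-2-[(1Z)-2-methylpenta-1,4-dien-1-yl]-1,3,6,2-dioxazaborocane-4,8-dione
Product: 10 methyl rac-(2R,3R)-2-methyl-3-(6-methyl-4,8-dioxo-1,3,6,2-dioxazaborocan-2-yl)-2-(prop-2-en-1-yl)-3,4-dihydro-2H-chromene-6-carboxylate (boron cis to allyl), via ortho-quinone methide 9 (not isolated)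
Conditions: 5 (3 equiv), iPr2NEt, MeCN, 80–100 °C (sealed tube), 8 added in portions over several hours
Reagents that add atoms: none
Why: Proposed new method: iPr2NEt removes the phenol proton of 8 and 1,4-elimination of NMe3 gives the electron-poor 1-oxadiene 9 (O1=C8a–C4a=C4), which should add across the C3=C2 alkene of 5 in an inverse-electron-demand oxa-[4+2] cycloaddition, concerted but asynchronous, with C4–C3 bonding ahead of O1–C2. The closest known reaction type is the thermal hetero-Diels–Alder reaction of ortho-quinone methides with unactivated 1,1-di- and trisubstituted alkenes to give 2,2-disubstituted chromans, and alkenyl MIDA boronates are known to keep their C–B bond in epoxidation, cyclopropanation and dipolar cycloaddition. Ring B is closed in the [4π+2π] mode, both new σ bonds (C4–C3 and O1–C2) forming on one face of the alkene. Regiochemistry: the methide carbon C4 should bond to the boron-bearing CH terminus because the positive charge that builds up then sits on the fully substituted C2, tertiary and β to the tetracoordinate boron (σ C–B hyperconjugation), where the phenoxide oxygen collapses on it. Stereochemistry: suprafacial addition transfers the Z geometry of 5 into the cis relationship of boron at C3 and allyl at C2, so both centres are set at once (C4 is not stereogenic, so endo/exo plays no part, and the product is racemic). The selectivities needed are cycloaddition over self-condensation of 9 (slow addition of 8 into excess 5), over ipso alkenyl transfer with loss of boron (the MIDA cage leaves boron no vacant orbital for a phenoxide ate complex) and over reaction at the monosubstituted allyl alkene (far less nucleophilic).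

Step 6
Reactants: 10 methyl rac-(2R,3R)-2-methyl-3-(6-methyl-4,8-dioxo-1,3,6,2-dioxazaborocan-2-yl)-2-(prop-2-en-1-yl)-3,4-dihydro-2H-chromene-6-carboxylate
Product: 12 methyl rac-(2R,3R)-3-hydroxy-2-methyl-2-(prop-2-en-1-yl)-3,4-dihydro-2H-chromene-6-carboxylate (hydroxyl cis to allyl), via chromanylboronic acid 11 (not isolated)
Conditions: aq. NaHCO3, MeOH/THF, rt; then 30% H2O2, 0 °C to rt
Reagents that add atoms: hydrogen peroxide, OO
Why: Mild hydrolysis of the MIDA ester and peroxide oxidation of the C–B bond (1,2-shift of C3 from boron to oxygen) should go with retention, so the hydroxyl takes the place of boron cis to the allyl group; β-aryloxy alkylboron compounds of this kind are known to survive to oxidation in the hydroboration–oxidation of chromenes.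

Step 7
Reactants: 12 methyl rac-(2R,3R)-3-hydroxy-2-methyl-2-(prop-2-en-1-yl)-3,4-dihydro-2H-chromene-6-carboxylate
Product: 13 methyl (2R,3R)-3-acetoxy-2-methyl-2-(prop-2-en-1-yl)-3,4-dihydro-2H-chromene-6-carboxylate
Conditions: immobilised Candida antarctica lipase B, vinyl acetate, tBuOMe, 40 °C, stopped near half conversion; chromatography
Reagents that add atoms: vinyl acetate, C=COC(C)=O
Why: Lipase-catalysed kinetic resolution by irreversible transesterification: by the empirical size rule for lipases (quaternary C2 as the large, C4H2 as the medium substituent) the (3R)-alcohol should be the fast-reacting enantiomer, so the (2R,3R)-acetate forms while the (2S,3S)-alcohol stays behind and is removed, which sets the absolute configuration.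

Step 8
Reactants: 13 methyl (2R,3R)-3-acetoxy-2-methyl-2-(prop-2-en-1-yl)-3,4-dihydro-2H-chromene-6-carboxylate; 14 2-methylbut-3-en-2-ol
Product: 15 methyl (2R,3R)-3-acetoxy-2-[(2E)-4-hydroxy-4-methylpent-2-en-1-yl]-2-methyl-3,4-dihydro-2H-chromene-6-carboxylate (the target)
Conditions: second-generation Grubbs catalyst RuCl2(H2IMes)(PCy3)(=CHPh) (5 mol %), 14 (8 equiv), CH2Cl2, 40 °C
Reagents that add atoms: none
Why: Olefin cross-metathesis of a terminal allyl group with an excess of a tertiary allylic alcohol that hardly homodimerises should give the E alkene because of the bulky carbinol end, and it leaves ester, acetate and both stereocentres untouched.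

**Compound list**

1 | propyne | CC#C | starting material
2 | diethyl prop-2-en-1-yl phosphate | C=CCOP(=O)(OCC)OCC | starting material
3 | (Z)-4,4,5,5-tetramethyl-2-(2-methylpenta-1,4-dien-1-yl)-1,3,2-dioxaborolane | CC1(C)OB(/C=C(/C)CC=C)OC1(C)C | intermediate
4 | [(1Z)-2-methylpenta-1,4-dien-1-yl]boronic acid | OB(O)/C=C(/C)CC=C | intermediate
5 | 6-methyl-2-[(1Z)-2-methylpenta-1,4-dien-1-yl]-1,3,6,2-dioxazaborocane-4,8-dione | CN1CC(=O)OB(/C=C(/C)CC=C)OC(=O)C1 | intermediate
6 | methyl 3-formyl-4-hydroxybenzoate | COC(=O)c1ccc(O)c(C=O)c1 | starting material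
7 | methyl 3-[(dimethylamino)methyl]-4-hydroxybenzoate | COC(=O)c1ccc(O)c(CN(C)C)c1 | intermediate
8 | [2-hydroxy-5-(methoxycarbonyl)phenyl]-N,N,N-trimethylmethanaminium iodide | COC(=O)c1ccc(O)c(C[N+](C)(C)C)c1.[I-] | intermediate
9 | methyl 3-methylidene-4-oxocyclohexa-1,5-diene-1-carboxylate (ortho-quinone methide) | C=C1C=C(C(=O)OC)C=CC1=O | intermediate
10 | methyl rac-(2R,3R)-2-methyl-3-(6-methyl-4,8-dioxo-1,3,6,2-dioxazaborocan-2-yl)-2-(prop-2-en-1-yl)-3,4-dihydro-2H-chromene-6-carboxylate | COC(=O)c1ccc2c(c1)C[C@@H](B3OC(=O)CN(C)CC(=O)O3)[C@@](C)(CC=C)O2 | intermediate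
11 | rac-[(2R,3R)-6-(methoxycarbonyl)-2-methyl-2-(prop-2-en-1-yl)-3,4-dihydro-2H-chromen-3-yl]boronic acid | COC(=O)c1ccc2c(c1)C[C@@H](B(O)O)[C@@](C)(CC=C)O2 | intermediate
12 | methyl rac-(2R,3R)-3-hydroxy-2-methyl-2-(prop-2-en-1-yl)-3,4-dihydro-2H-chromene-6-carboxylate | COC(=O)c1ccc2c(c1)C[C@@H](O)[C@@](C)(CC=C)O2 | intermediate
13 | methyl (2R,3R)-3-acetoxy-2-methyl-2-(prop-2-en-1-yl)-3,4-dihydro-2H-chromene-6-carboxylate | COC(=O)c1ccc2c(c1)C[C@@H](OC(C)=O)[C@@](C)(CC=C)O2 | intermediate
14 | 2-methylbut-3-en-2-ol | C=CC(C)(C)O | starting material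
15 | methyl (2R,3R)-3-acetoxy-2-[(2E)-4-hydroxy-4-methylpent-2-en-1-yl]-2-methyl-3,4-dihydro-2H-chromene-6-carboxylate | COC(=O)c1ccc2c(c1)C[C@@H](OC(C)=O)[C@@](C)(C/C=C/C(C)(C)O)O2 | target

**Step count and risks**

Total steps: 8. Longest linear sequence: 6 (steps 3, 4, 5, 6, 7, 8; equally steps 1, 2, 5, 6, 7, 8).

Steps most likely to fail:

1. Step 5 (the cycloaddition). The quinone methide may oligomerise faster than it is trapped by the moderately nucleophilic borylalkene, or the alkenyl group may be transferred to C4 with loss of boron in place of ring closure. The fallback makes the two bonds one after the other by known chemistry. It sets out from 8 and the boronic acid 4, taken on crude after the periodate cleavage of step 2. Heating with K2CO3 in toluene/water should transfer the alkenyl group from boron to the methide carbon of 9 through a phenoxide–boron ate complex (Petasis-type conjugate alkenylation, alkene geometry retained) to give methyl 4-hydroxy-3-[(2Z)-3-methylhexa-2,5-dien-1-yl]benzoate F1. Epoxidation of the trisubstituted alkene of F1 with mCPBA in CH2Cl2 at 0 °C should give the cis-epoxide methyl 4-hydroxy-3-{[rac-(2R,3S)-3-methyl-3-(prop-2-en-1-yl)oxiran-2-yl]methyl}benzoate F2, which is not isolated. A catalytic amount of camphorsulfonic acid should bring about 6-endo opening by the phenol at the tertiary carbon with inversion, so the Z geometry again ends as the cis relationship of hydroxyl and allyl. The fallback returns to the route at racemic 12.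

2. Step 7 (the enzymatic resolution). The lipase may accept the alcohol next to the quaternary carbon too slowly, or discriminate poorly between the enantiomers. The fallback is a resolution through covalent diastereomers. Setting out from 12, esterification with (S)-2-methoxy-2-phenylacetic acid (DCC, DMAP, CH2Cl2) should give two diastereomeric esters: methyl (2R,3R)-3-{[(2S)-2-methoxy-2-phenylacetyl]oxy}-2-methyl-2-(prop-2-en-1-yl)-3,4-dihydro-2H-chromene-6-carboxylate F3 and its (2S,3S)-chromanyl diastereomer F4. They are separated by chromatography or crystallisation and assigned by the shielding model for such esters. Methanolysis of F3 (K2CO3, MeOH) should free methyl (2R,3R)-3-hydroxy-2-methyl-2-(prop-2-en-1-yl)-3,4-dihydro-2H-chromene-6-carboxylate F5 as a single enantiomer. Acetylation (Ac2O, pyridine, DMAP) returns to the route at 13.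

3. Step 1 (the borylallylation). The copper–boryl species may borylate the allyl phosphate directly, or the acidic C–H of propyne may protonate the alkenylcopper intermediate. The fallback builds 3 by bromoboration and cross-coupling. Setting out from 1, BBr3 in CH2Cl2 at −78 °C should add syn across the triple bond to give (Z)-dibromo(2-bromoprop-1-en-1-yl)borane F6, which pinacol converts into (Z)-2-(2-bromoprop-1-en-1-yl)-4,4,5,5-tetramethyl-1,3,2-dioxaborolane F7. Negishi coupling of F7 with allylzinc bromide, C3H5ZnBr, catalysed by Pd(PtBu3)2 in THF at rt, should proceed with retention and returns to the route at 3.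

**Further compounds**

F1 | step 5 | methyl 4-hydroxy-3-[(2Z)-3-methylhexa-2,5-dien-1-yl]benzoate | COC(=O)c1ccc(O)c(C/C=C(/C)CC=C)c1
F2 | step 5 | methyl 4-hydroxy-3-{[rac-(2R,3S)-3-methyl-3-(prop-2-en-1-yl)oxiran-2-yl]methyl}benzoate | COC(=O)c1ccc(O)c(C[C@H]2O[C@@]2(C)CC=C)c1
F3 | step 7 | methyl (2R,3R)-3-{[(2S)-2-methoxy-2-phenylacetyl]oxy}-2-methyl-2-(prop-2-en-1-yl)-3,4-dihydro-2H-chromene-6-carboxylate | COC(=O)c1ccc2c(c1)C[C@@H](OC(=O)[C@@H](OC)c3ccccc3)[C@@](C)(CC=C)O2
F4 | step 7 | methyl (2S,3S)-3-{[(2S)-2-methoxy-2-phenylacetyl]oxy}-2-methyl-2-(prop-2-en-1-yl)-3,4-dihydro-2H-chromene-6-carboxylate | COC(=O)c1ccc2c(c1)C[C@H](OC(=O)[C@@H](OC)c3ccccc3)[C@](C)(CC=C)O2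
F5 | step 7 | methyl (2R,3R)-3-hydroxy-2-methyl-2-(prop-2-en-1-yl)-3,4-dihydro-2H-chromene-6-carboxylate (single enantiomer) | COC(=O)c1ccc2c(c1)C[C@@H](O)[C@@](C)(CC=C)O2
F6 | step 1 | (Z)-dibromo(2-bromoprop-1-en-1-yl)borane | BrB(Br)/C=C(/C)Br
F7 | step 1 | (Z)-2-(2-bromoprop-1-en-1-yl)-4,4,5,5-tetramethyl-1,3,2-dioxaborolane | CC1(C)OB(/C=C(/C)Br)OC1(C)C
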